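## Structural features

The target 35 is an achiral, strictly linear chain of eight polyhydroxybenzene rings joined only through seven diaryl ether oxygens; it has twenty-one free phenolic hydroxyls, no ring–ring carbon–carbon bond and no stereocentre, so no stereocentres stand next to each other and no configuration has to be set. Lettered from the phloroglucinol-type end, ring A is 2,4,6-trihydroxyphenyl, rings B and D are 2,6-dihydroxy-1,4-phenylene units whose ether oxygen toward ring C or ring E sits on the carbon between the two hydroxyls while the other ether oxygen sits on the open para carbon, and ring H is 3,4,5-trihydroxyphenyl. Rings C, E and G each carry five oxygens and one C–H, with two ether oxygens on neighbouring carbons; the ether carbon next to the C–H points to ring B in ring C and to ring F in rings E and G. Ring F has four oxygens: ethers at C1 (to ring E) and C5 (to ring G) and hydroxyls at C3 and C4. The pyrogallol and hydroxyquinol arrays are oxidised to quinones by air, fastest as phenoxides, and the phloroglucinol-type ring A can be O-alkylated by acidic alcohols, so all hydroxyls travel as methyl ethers and the few free phenols of the route are handled under argon. The real difficulty is positional control over seven C–O–C bridges among thirty-five oxygen-bearing ring carbons, together with the crowding at the B–O–C ether (three ortho substituents) and the D–O–E ether (four). The key step uses the fact that in ring F the ether carbon C1 is para and the ether carbon C5 ortho to the hydroxyl carbon C4, with the second hydroxyl carbon C3 at the other ortho position, so a formyl group on C4 activates all three carbons for fluoride displacement and is later exchanged for the C4 hydroxyl. Rings B and D show the same para relation between their crowded oxygen-bearing carbon and their open ether carbon, which lets linchpin 4 serve three times.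

## Logic of the disconnections

35 from 34. The twenty O–CH3 bonds are cut last in the forward sense. Methyl ethers come with the building blocks, mask every oxidation-prone hydroxyl and are small at the crowded ethers. The gain is that every intermediate is a neutral, air-tolerant, chromatographable compound. The forward step must dealkylate exhaustively at sp3 carbon, leave the seven aryl–oxygen–aryl bonds alone, and be quenched without an alcohol.

34 from 32 from 31. The ring F hydroxyl carbon C4 of 34 is traced back to a formyl-bearing carbon (32), and the neighbouring methoxy carbon C3 to a C–F carbon (31). The formyl group is the activator that the key step needs, and it stands exactly where an oxygen is wanted. The gain is that ring F reduces to a single commercial arene. The forward steps require methoxide to choose the C–F carbon over the two C–OAr carbons, and the peracid to oxidise the aldehyde faster than the electron-rich rings.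

31 from 24, 4 and 29. The two aryl–oxygen bonds at ring F C1 (to ring E) and C5 (to ring G) are cut. This is the only place where one small electrophile can unite a five-ring and a two-ring fragment, and both carbons are activated by the same formyl group. The gain is the largest in the route: an octamer falls into a pentamer phenol, a dimer phenol and 4. The forward step needs para selectivity for the first phenoxide and mono-substitution in each stage.

29 from 27 from 25 and 26. The ring G phenol oxygen is traced back to a formyl group (27), and the G–O–H ether bond is cut at the ring G carbon that lies ortho to that formyl group. The reason is that 26 is commercial and its ortho formyl group assists copper-mediated C–O coupling. The gain is a two-step access to 29. The demand is coupling at a bromide flanked by formyl and methoxy groups.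

24 from 23, 22, 20, then 17 and 19 (19 from 18). The D–O–E bond is cut at the ring E carbon. This ether has four ortho substituents, so the electrophile is made as reactive as possible: a bromoquinone. After reduction, the two hydroxyls of ring E are told apart by acylating the one next to the C–H (22), methylating the other (23) and removing the acyl group (24). Compared with a route that builds every ring from quinones, hydroxyl differentiation is now needed only once. The demands are attack at the C–Br carbon of 19 and site-selective acylation of 21.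

17 from 15 from 13 and 4. The crowded ring D hydroxyl is traced back to a formyl group, the two ring D methoxy carbons to C–F carbons, and the C–O–D bond is cut at the open para carbon of ring D. This repeats the logic of the key step, so the crowded phenol appears without any protecting group. The demand is again para selectivity, helped here by a di-ortho-substituted phenoxide.

13 from 11 from 8 and 10 (10 from 9). The ring C hydroxyl is traced back to a formyl group, and the B–O–C bond is cut at the ring C carbon ortho to it, which carries bromine and only one ortho substituent. The aryl–formyl bond of 10 is cut back to 9, whose two free positions are equivalent. The demand is copper-mediated coupling of a 2,6-disubstituted phenoxide.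

8 from 6 from 3 and 4 (3 from 1). Ring B is built exactly as ring D: a hydroxyl from a formyl group, two methoxy groups from fluorides, and the A–O–B bond at the para carbon of 4. The ring A phenol 3 comes from aldehyde 1 by the same formyl-to-hydroxyl exchange.

## Other disconnections considered

Alternative 1: The cut opens ring C between its two ether-bearing carbons and between its C–H carbon and the neighbouring hydroxyl carbon (Danheiser benzannulation).
- Forward step: heating the aryloxyacetylene A2 with the racemic cyclobutenone A3 should give a vinylketene by four-electron ring opening. This adds (2+2) to the ynol ether, the new vinylcyclobutenone opens, and six-electron closure with tautomerisation gives the phenol A1.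
- In favour: the two crowded neighbouring aryloxy groups of ring C arrive on the two components, so neither the B–O–C nor the C–O–D ether is made by substitution at a crowded arene carbon. The conditions are neutral and metal-free, and the regiochemistry follows from the polarity of the ynol ether. In avoiding copper coupling of a hindered phenoxide it is the better of the two plans.
- Against: A2 must be made from the hindered phenol 8 through a dichlorovinyl ether and elimination, and aryloxyacetylenes are thermally labile and weaker ketenophiles than alkoxyacetylenes. A3 needs a multi-step preparation from a squaric ester. The phenol of A1 stands at a position that must then be methylated, the benzyl group must be removed, and the D–O–E ether and the whole ring F junction remain unsolved.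
- Comparison: on structure it builds one ring and two C–C bonds in the middle of one half, whereas the chosen step joins the two halves. On mechanism it is a pericyclic cascade against polar addition–elimination, and the two are equal in convergence at their own junctions. On step economy it is worse: about nine operations from 8 to the stage of 17, against four (steps 5 to 8).

Alternative 2: The cut removes the two ring D bonds that run from each C–H carbon to its substituted neighbour (formal (3+3) cyclocondensation).
- Forward step: TiCl4 should condense the bis(silyloxy)diene A5 with the 2-aryloxymalonaldehyde A6 to the salicylate A4, with the crowded ring D phenol free.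
- In favour: the regiochemistry is fixed by the components, so there is no para/ortho question as there is on 4; in this respect it is the better plan. The crowded phenol is free from the outset, which equals the chosen plan.
- Against: A6 requires O-alkylation of the hindered phenol 13 and a double formylation, and malonaldehydes self-condense. TiCl4 meets eleven aryl methyl ethers in chelating arrays and may cleave some. The ester stands where ring D needs oxygen and must be degraded (reduction, oxidation to the aldehyde, peracid, methylation) while the neighbouring phenol has to be kept distinct. The D–O–E ether is still unsolved.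
- Comparison: on structure it closes a ring that the chosen plan buys as 4. On mechanism it is Lewis-acid carbonyl chemistry against base-mediated substitution. On step economy it needs about eight steps from 13 to the stage of 17, against two (steps 7 and 8).

Alternative 3: The cut opens ring G between the future ring F ether carbon and the lone C–H carbon (squarate ring expansion).
- Forward step: thermolysis of the racemic vinylcyclobutenone A8 should open it to a dienylketene, whose six-electron closure and tautomerisation give A7, identical in structure with 29.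
- In favour: all five oxygens are placed by construction, the free phenol appears exactly where the key step needs it, and neither copper coupling at a di-ortho-substituted bromide nor a peracid is used. It is the equal of steps 14 and 15 in outcome and the better in regiochemical certainty.
- Against: the mixed squarate A9 behind A8 cannot be made simply by phenoxide displacing methoxide (the exchange is uphill), so an acid chloride detour is needed. The vinyl-lithium reagent must choose one of two carbonyls of A9 and is generated with tert-butyllithium. The tertiary alkoxide must then be methylated.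
- Comparison: on structure it builds a ring that is not the bottleneck and does not connect the halves. On mechanism it is pericyclic against polar. On step economy it needs about four steps against two.

Key step: step 16

Remark on the chemistry: 35 is achiral and is taken as the neutral polyphenol; a ring-by-ring comparison of 35 with 24, 29, 31 and 34 shows the same oxygenation pattern on every ring, so no structure needed correction.

Remark on names: (A–B aryloxy) is 2,6-dimethoxy-4-(2,4,6-trimethoxyphenoxy)phenoxy, the oxy group of 8. (A–B–C aryloxy), (A–B–C–D aryloxy), (A–B–C–D–E aryloxy) and (G–H aryloxy) are the oxy groups of 13, 17, 24 and 29.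

## Route

Step 1
Reactants: 1 2,4,6-trimethoxybenzaldehyde
Product: 3 2,4,6-trimethoxyphenol, via aryl formate 2 (not isolated)
Conditions: mCPBA, CH2Cl2, 0 °C to rt; then MeOH, HCl (cat.), rt
Reagents that add atoms: meta-chloroperoxybenzoic acid (mCPBA), O=C(OO)c1cccc(Cl)c1
Why: Baeyer–Villiger oxidation; the peracid adds to the aldehyde and the 2,4,6-trioxygenated aryl group migrates to oxygen in preference to hydride, and acidic methanolysis then cleaves formate 2 without exposing the electron-rich phenol to base and air.

Step 2
Reactants: 3 2,4,6-trimethoxyphenol; 4 2,4,6-trifluorobenzaldehyde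
Product: 6 2,6-dimethoxy-4-(2,4,6-trimethoxyphenoxy)benzaldehyde, via difluoro aldehyde 5 (not isolated)
Conditions: Cs2CO3, DMSO, 20 °C; then NaOMe, MeOH, 50 °C
Reagents that add atoms: sodium methoxide, [Na+].[O-]C
Why: Nucleophilic aromatic substitution by addition–elimination; the di-ortho-substituted phenoxide should attack the para C–F carbon of 4, and methoxide then replaces the two equivalent ortho fluorides, a C–F carbon being far more reactive toward addition than the C–OAr carbon already formed.

Step 3
Reactants: 6 2,6-dimethoxy-4-(2,4,6-trimethoxyphenoxy)benzaldehyde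
Product: 8 2,6-dimethoxy-4-(2,4,6-trimethoxyphenoxy)phenol, via aryl formate 7 (not isolated)
Conditions: mCPBA, CH2Cl2, 0 °C; then MeOH, HCl (cat.), rt, Ar
Reagents that add atoms: meta-chloroperoxybenzoic acid (mCPBA), O=C(OO)c1cccc(Cl)c1
Why: Baeyer–Villiger oxidation; the formyl group sits between two methoxy groups and para to an aryloxy group, so aryl migration is strongly favoured and the crowded ring B phenol is set free without a protecting group.

Step 4
Reactants: 9 5-bromo-1,2,3-trimethoxybenzene
Product: 10 6-bromo-2,3,4-trimethoxybenzaldehyde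
Conditions: Cl2CHOMe, TiCl4, CH2Cl2, −10 to 0 °C; then H2O
Reagents that add atoms: dichloromethyl methyl ether, COC(Cl)Cl; water, O
Why: Rieche formylation (electrophilic aromatic substitution); the two free positions of 9 are equivalent and each is ortho to one methoxy group and para to another, so a single aldehyde with bromine ortho to the formyl group should result.

Step 5
Reactants: 8 2,6-dimethoxy-4-(2,4,6-trimethoxyphenoxy)phenol; 10 6-bromo-2,3,4-trimethoxybenzaldehyde
Product: 11 2,3,4-trimethoxy-6-(A–B aryloxy)benzaldehyde
Conditions: CuI (10 mol %), picolinic acid (20 mol %), K3PO4, DMSO, 90 °C, Ar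
Reagents that add atoms: none
Why: Ullmann-type C–O coupling; the bromide of 10 has only the formyl group as ortho substituent, which activates it and can coordinate copper, and picolinate-ligated monovalent copper is the kind of catalyst used for 2,6-disubstituted phenols.

Step 6
Reactants: 11 2,3,4-trimethoxy-6-(A–B aryloxy)benzaldehyde
Product: 13 2,3,4-trimethoxy-6-(A–B aryloxy)phenol, via aryl formate 12 (not isolated)
Conditions: mCPBA, CH2Cl2, 0 °C; then MeOH, HCl (cat.), rt, Ar
Reagents that add atoms: meta-chloroperoxybenzoic acid (mCPBA), O=C(OO)c1cccc(Cl)c1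
Why: Baeyer–Villiger oxidation; the formyl group has oxygen donors at both ortho positions and at the para position, so the ring C aryl group migrates and the hydroxyl appears between the B-ring ether and a methoxy group.

Step 7
Reactants: 13 2,3,4-trimethoxy-6-(A–B aryloxy)phenol; 4 2,4,6-trifluorobenzaldehyde
Product: 15 2,6-dimethoxy-4-(A–B–C aryloxy)benzaldehyde, via difluoro aldehyde 14 (not isolated)
Conditions: Cs2CO3, DMSO, 20 °C; then NaOMe, MeOH, 50 °C
Reagents that add atoms: sodium methoxide, [Na+].[O-]C
Why: Nucleophilic aromatic substitution as in step 2; the phenoxide of 13 is flanked by an aryloxy and a methoxy group and should therefore prefer the open para C–F carbon of 4, after which methoxide replaces both ortho fluorides.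

Step 8
Reactants: 15 2,6-dimethoxy-4-(A–B–C aryloxy)benzaldehyde
Product: 17 2,6-dimethoxy-4-(A–B–C aryloxy)phenol, via aryl formate 16 (not isolated)
Conditions: mCPBA, CH2Cl2, 0 °C; then MeOH, HCl (cat.), rt, Ar
Reagents that add atoms: meta-chloroperoxybenzoic acid (mCPBA), O=C(OO)c1cccc(Cl)c1
Why: Baeyer–Villiger oxidation as in step 3; a slight excess of peracid at 0 °C is used because the aldehyde should react much faster than the polymethoxyarene rings.

Step 9
Reactants: 18 2,6-dimethoxy-1,4-benzoquinone
Product: 19 3-bromo-2,6-dimethoxy-1,4-benzoquinone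
Conditions: Br2 (1 equiv), NaOAc, AcOH, rt
Reagents that add atoms: bromine, BrBr
Why: Electrophilic bromination of a vinylogous ester at its alpha carbon (addition of bromine, loss of HBr to acetate); one equivalent and the deactivating first bromine should hold the reaction at the mono-bromide.

Step 10
Reactants: 17 2,6-dimethoxy-4-(A–B–C aryloxy)phenol; 19 3-bromo-2,6-dimethoxy-1,4-benzoquinone
Product: 20 2,6-dimethoxy-3-(A–B–C–D aryloxy)-1,4-benzoquinone
Conditions: Cs2CO3, MeCN, 0 °C to rt, Ar
Reagents that add atoms: none
Why: Addition–elimination of a phenoxide on a haloquinone; attack at the C–Br carbon is followed by irreversible loss of bromide, attack at a methoxy-bearing carbon is reversible because aryloxide is the better leaving group, and the high electrophilicity of the quinone should let the tetra-ortho-substituted ether form at room temperature.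

Step 11
Reactants: 20 2,6-dimethoxy-3-(A–B–C–D aryloxy)-1,4-benzoquinone
Product: 22 4-hydroxy-3,5-dimethoxy-2-(A–B–C–D aryloxy)phenyl pivalate, via hydroquinone 21 (not isolated)
Conditions: Na2S2O4, EtOAc/H2O, rt; then PivCl (1 equiv), pyridine, CH2Cl2, −20 to 0 °C, Ar
Reagents that add atoms: pivaloyl chloride, CC(C)(C)C(Cl)=O
Why: Dithionite reduction of the quinone followed by kinetically selective O-acylation; the hydroxyl next to the ring C–H should be acylated by the bulky acid chloride, the hydroxyl between two methoxy groups being shielded and hydrogen-bonded.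

Step 12
Reactants: 22 4-hydroxy-3,5-dimethoxy-2-(A–B–C–D aryloxy)phenyl pivalate
Product: 23 3,4,5-trimethoxy-2-(A–B–C–D aryloxy)phenyl pivalate
Conditions: MeI, K2CO3, DMF, rt
Reagents that add atoms: iodomethane, CI
Why: Williamson O-methylation of the remaining crowded phenol; the aryl pivalate is stable to carbonate in an aprotic solvent and cannot migrate to the para oxygen.

Step 13
Reactants: 23 3,4,5-trimethoxy-2-(A–B–C–D aryloxy)phenyl pivalate
Product: 24 3,4,5-trimethoxy-2-(A–B–C–D aryloxy)phenol (protected A–B–C–D–E pentamer phenol)
Conditions: NaOMe, MeOH/THF, rt; then aq. HCl, Ar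
Reagents that add atoms: none
Why: Methanolysis (transesterification) of the aryl pivalate; aryl and methyl ethers are inert to methoxide at room temperature, and the phenol next to the ring E C–H is released.

Step 14
Reactants: 25 3,4,5-trimethoxyphenol; 26 2-bromo-3,4,5-trimethoxybenzaldehyde
Product: 27 3,4,5-trimethoxy-2-(3,4,5-trimethoxyphenoxy)benzaldehyde
Conditions: CuI (10 mol %), picolinic acid (20 mol %), K3PO4, DMSO, 90 °C, Ar
Reagents that add atoms: none
Why: Ullmann-type C–O coupling; the phenol is unhindered and electron-rich, and the bromide, though flanked by formyl and methoxy groups, is activated by the ortho formyl group.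

Step 15
Reactants: 27 3,4,5-trimethoxy-2-(3,4,5-trimethoxyphenoxy)benzaldehyde
Product: 29 3,4,5-trimethoxy-2-(3,4,5-trimethoxyphenoxy)phenol (protected G–H phenol), via aryl formate 28 (not isolated)
Conditions: mCPBA, CH2Cl2, 0 °C; then MeOH, HCl (cat.), rt, Ar
Reagents that add atoms: meta-chloroperoxybenzoic acid (mCPBA), O=C(OO)c1cccc(Cl)c1
Why: Baeyer–Villiger oxidation; an ortho aryloxy and a para methoxy donor make the ring G aryl group migrate, as for simple 3,4,5-trimethoxybenzaldehydes.

Step 16
Reactants: 24 3,4,5-trimethoxy-2-(A–B–C–D aryloxy)phenol; 4 2,4,6-trifluorobenzaldehyde; 29 3,4,5-trimethoxy-2-(3,4,5-trimethoxyphenoxy)phenol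
Product: 31 2-fluoro-4-(A–B–C–D–E aryloxy)-6-(G–H aryloxy)benzaldehyde (protected octaaryl ether), via difluoro aldehyde 30 (not isolated)
Conditions: Cs2CO3, DMSO, 20 °C (24 added slowly to 4); then 29, Cs2CO3, 70 °C, Ar
Reagents that add atoms: none
Why: The cesium phenoxide of 24 adds to the carbon of 4 para to the formyl group, giving a Meisenheimer anion whose charge is carried by the carbonyl oxygen and stabilised inductively by the two remaining C–F bonds; loss of fluoride gives 30. The phenoxide of 29 then repeats the addition–elimination on warming at one of the two now equivalent ortho C–F carbons and gives 31. The closest known reaction type is the displacement of ortho and para fluorides of fluorobenzaldehydes by phenoxides in dipolar aprotic solvents. No ring is closed and no stereocentre is formed; the step makes the two aryl–oxygen bonds of ring F. It needs para selectivity in the first stage, which should follow from the non-chelating cesium/DMSO medium, the low temperature and the bulk of the phenoxide of 24, whose oxygen lies next to a fully substituted aryloxy group. It needs mono-substitution in each stage, which the stoichiometry and the deactivation of the ring by each new aryloxy donor should secure, so the last fluoride survives at 70 °C. Exchange of an aryloxy group already in place is disfavoured because addition at a C–F carbon is much faster than at a C–OAr carbon.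

Step 17
Reactants: 31 2-fluoro-4-(A–B–C–D–E aryloxy)-6-(G–H aryloxy)benzaldehyde
Product: 32 2-methoxy-4-(A–B–C–D–E aryloxy)-6-(G–H aryloxy)benzaldehyde
Conditions: NaOMe, MeOH/DMSO, 50 °C
Reagents that add atoms: sodium methoxide, [Na+].[O-]C
Why: Nucleophilic aromatic substitution; methoxide attacks the only C–F carbon, ortho to the formyl group, and fluoride leaves much faster than either aryloxide, so both aryl ethers should be kept.

Step 18
Reactants: 32 2-methoxy-4-(A–B–C–D–E aryloxy)-6-(G–H aryloxy)benzaldehyde
Product: 34 2-methoxy-4-(A–B–C–D–E aryloxy)-6-(G–H aryloxy)phenol, via aryl formate 33 (not isolated)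
Conditions: mCPBA, CH2Cl2, 0 °C; then MeOH, HCl (cat.), rt, Ar
Reagents that add atoms: meta-chloroperoxybenzoic acid (mCPBA), O=C(OO)c1cccc(Cl)c1
Why: Baeyer–Villiger oxidation; the ring F aryl group carries oxygen donors at both ortho positions and the para position and migrates to peroxide oxygen, turning the activating formyl carbon into the ring F C4 hydroxyl.

Step 19
Reactants: 34 2-methoxy-4-(A–B–C–D–E aryloxy)-6-(G–H aryloxy)phenol
Product: 35 CNP0309601.0 (the free octaaryl heptaether with twenty-one hydroxyls)
Conditions: BBr3 (large excess), CH2Cl2, −78 °C to rt; then H2O, 0 °C, Ar; reverse-phase chromatography with acidified eluent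
Reagents that add atoms: none
Why: Lewis-acid ether cleavage; each methyl ether is complexed at oxygen and dealkylated by bromide at the methyl carbon (SN2), the seven diaryl ether bonds offer no sp3 carbon, and the aqueous quench avoids acid-catalysed re-etherification of the phloroglucinol-type ring A.

## Compound list

1 | 2,4,6-trimethoxybenzaldehyde | O=Cc1c(OC)cc(OC)cc1OC | starting material
2 | 2,4,6-trimethoxyphenyl formate | O=COc1c(OC)cc(OC)cc1OC | intermediate
3 | 2,4,6-trimethoxyphenol | Oc1c(OC)cc(OC)cc1OC | intermediate
4 | 2,4,6-trifluorobenzaldehyde | O=Cc1c(F)cc(F)cc1F | starting material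
5 | 2,6-difluoro-4-(2,4,6-trimethoxyphenoxy)benzaldehyde | O=Cc1c(F)cc(Oc2c(OC)cc(OC)cc2OC)cc1F | intermediate
6 | 2,6-dimethoxy-4-(2,4,6-trimethoxyphenoxy)benzaldehyde | O=Cc1c(OC)cc(Oc2c(OC)cc(OC)cc2OC)cc1OC | intermediate
7 | 2,6-dimethoxy-4-(2,4,6-trimethoxyphenoxy)phenyl formate | O=COc1c(OC)cc(Oc2c(OC)cc(OC)cc2OC)cc1OC | intermediate
8 | 2,6-dimethoxy-4-(2,4,6-trimethoxyphenoxy)phenol (A–B phenol) | Oc1c(OC)cc(Oc2c(OC)cc(OC)cc2OC)cc1OC | intermediate
9 | 5-bromo-1,2,3-trimethoxybenzene | COc1cc(Br)cc(OC)c1OC | starting material
10 | 6-bromo-2,3,4-trimethoxybenzaldehyde | O=Cc1c(Br)cc(OC)c(OC)c1OC | intermediate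
11 | 6-[2,6-dimethoxy-4-(2,4,6-trimethoxyphenoxy)phenoxy]-2,3,4-trimethoxybenzaldehyde | O=Cc1c(Oc2c(OC)cc(Oc3c(OC)cc(OC)cc3OC)cc2OC)cc(OC)c(OC)c1OC | intermediate
12 | 6-[2,6-dimethoxy-4-(2,4,6-trimethoxyphenoxy)phenoxy]-2,3,4-trimethoxyphenyl formate | O=COc1c(Oc2c(OC)cc(Oc3c(OC)cc(OC)cc3OC)cc2OC)cc(OC)c(OC)c1OC | intermediate
13 | 6-[2,6-dimethoxy-4-(2,4,6-trimethoxyphenoxy)phenoxy]-2,3,4-trimethoxyphenol (A–B–C phenol) | Oc1c(Oc2c(OC)cc(Oc3c(OC)cc(OC)cc3OC)cc2OC)cc(OC)c(OC)c1OC | intermediate
14 | 2,6-difluoro-4-(A–B–C aryloxy)benzaldehyde | O=Cc1c(F)cc(Oc2c(Oc3c(OC)cc(Oc4c(OC)cc(OC)cc4OC)cc3OC)cc(OC)c(OC)c2OC)cc1F | intermediate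
15 | 2,6-dimethoxy-4-(A–B–C aryloxy)benzaldehyde | O=Cc1c(OC)cc(Oc2c(Oc3c(OC)cc(Oc4c(OC)cc(OC)cc4OC)cc3OC)cc(OC)c(OC)c2OC)cc1OC | intermediate
16 | 2,6-dimethoxy-4-(A–B–C aryloxy)phenyl formate | O=COc1c(OC)cc(Oc2c(Oc3c(OC)cc(Oc4c(OC)cc(OC)cc4OC)cc3OC)cc(OC)c(OC)c2OC)cc1OC | intermediate
17 | 2,6-dimethoxy-4-(A–B–C aryloxy)phenol (A–B–C–D phenol) | Oc1c(OC)cc(Oc2c(Oc3c(OC)cc(Oc4c(OC)cc(OC)cc4OC)cc3OC)cc(OC)c(OC)c2OC)cc1OC | intermediate
18 | 2,6-dimethoxy-1,4-benzoquinone | COC1=CC(=O)C=C(OC)C1=O | starting material
19 | 3-bromo-2,6-dimethoxy-1,4-benzoquinone | COC1=CC(=O)C(Br)=C(OC)C1=O | intermediate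
20 | 2,6-dimethoxy-3-(A–B–C–D aryloxy)-1,4-benzoquinone | COC1=CC(=O)C(Oc2c(OC)cc(Oc3c(Oc4c(OC)cc(Oc5c(OC)cc(OC)cc5OC)cc4OC)cc(OC)c(OC)c3OC)cc2OC)=C(OC)C1=O | intermediate
21 | 3,5-dimethoxy-2-(A–B–C–D aryloxy)benzene-1,4-diol | Oc1cc(OC)c(O)c(OC)c1Oc1c(OC)cc(Oc2c(Oc3c(OC)cc(Oc4c(OC)cc(OC)cc4OC)cc3OC)cc(OC)c(OC)c2OC)cc1OC | intermediate
22 | 4-hydroxy-3,5-dimethoxy-2-(A–B–C–D aryloxy)phenyl pivalate | CC(C)(C)C(=O)Oc1cc(OC)c(O)c(OC)c1Oc1c(OC)cc(Oc2c(Oc3c(OC)cc(Oc4c(OC)cc(OC)cc4OC)cc3OC)cc(OC)c(OC)c2OC)cc1OC | intermediate
23 | 3,4,5-trimethoxy-2-(A–B–C–D aryloxy)phenyl pivalate | CC(C)(C)C(=O)Oc1cc(OC)c(OC)c(OC)c1Oc1c(OC)cc(Oc2c(Oc3c(OC)cc(Oc4c(OC)cc(OC)cc4OC)cc3OC)cc(OC)c(OC)c2OC)cc1OC | intermediate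
24 | 3,4,5-trimethoxy-2-(A–B–C–D aryloxy)phenol (protected A–B–C–D–E pentamer phenol) | Oc1cc(OC)c(OC)c(OC)c1Oc1c(OC)cc(Oc2c(Oc3c(OC)cc(Oc4c(OC)cc(OC)cc4OC)cc3OC)cc(OC)c(OC)c2OC)cc1OC | intermediate
25 | 3,4,5-trimethoxyphenol | COc1cc(O)cc(OC)c1OC | starting material
26 | 2-bromo-3,4,5-trimethoxybenzaldehyde | O=Cc1cc(OC)c(OC)c(OC)c1Br | starting material
27 | 3,4,5-trimethoxy-2-(3,4,5-trimethoxyphenoxy)benzaldehyde | O=Cc1cc(OC)c(OC)c(OC)c1Oc1cc(OC)c(OC)c(OC)c1 | intermediate
28 | 3,4,5-trimethoxy-2-(3,4,5-trimethoxyphenoxy)phenyl formate | O=COc1cc(OC)c(OC)c(OC)c1Oc1cc(OC)c(OC)c(OC)c1 | intermediate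
29 | 3,4,5-trimethoxy-2-(3,4,5-trimethoxyphenoxy)phenol (protected G–H phenol) | Oc1cc(OC)c(OC)c(OC)c1Oc1cc(OC)c(OC)c(OC)c1 | intermediate
30 | 2,6-difluoro-4-(A–B–C–D–E aryloxy)benzaldehyde | O=Cc1c(F)cc(Oc2cc(OC)c(OC)c(OC)c2Oc2c(OC)cc(Oc3c(Oc4c(OC)cc(Oc5c(OC)cc(OC)cc5OC)cc4OC)cc(OC)c(OC)c3OC)cc2OC)cc1F | intermediate
31 | 2-fluoro-4-(A–B–C–D–E aryloxy)-6-(G–H aryloxy)benzaldehyde | O=Cc1c(F)cc(Oc2cc(OC)c(OC)c(OC)c2Oc2c(OC)cc(Oc3c(Oc4c(OC)cc(Oc5c(OC)cc(OC)cc5OC)cc4OC)cc(OC)c(OC)c3OC)cc2OC)cc1Oc1cc(OC)c(OC)c(OC)c1Oc1cc(OC)c(OC)c(OC)c1 | intermediate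
32 | 2-methoxy-4-(A–B–C–D–E aryloxy)-6-(G–H aryloxy)benzaldehyde | O=Cc1c(OC)cc(Oc2cc(OC)c(OC)c(OC)c2Oc2c(OC)cc(Oc3c(Oc4c(OC)cc(Oc5c(OC)cc(OC)cc5OC)cc4OC)cc(OC)c(OC)c3OC)cc2OC)cc1Oc1cc(OC)c(OC)c(OC)c1Oc1cc(OC)c(OC)c(OC)c1 | intermediate
33 | 2-methoxy-4-(A–B–C–D–E aryloxy)-6-(G–H aryloxy)phenyl formate | O=COc1c(OC)cc(Oc2cc(OC)c(OC)c(OC)c2Oc2c(OC)cc(Oc3c(Oc4c(OC)cc(Oc5c(OC)cc(OC)cc5OC)cc4OC)cc(OC)c(OC)c3OC)cc2OC)cc1Oc1cc(OC)c(OC)c(OC)c1Oc1cc(OC)c(OC)c(OC)c1 | intermediate
34 | 2-methoxy-4-(A–B–C–D–E aryloxy)-6-(G–H aryloxy)phenol | Oc1c(OC)cc(Oc2cc(OC)c(OC)c(OC)c2Oc2c(OC)cc(Oc3c(Oc4c(OC)cc(Oc5c(OC)cc(OC)cc5OC)cc4OC)cc(OC)c(OC)c3OC)cc2OC)cc1Oc1cc(OC)c(OC)c(OC)c1Oc1cc(OC)c(OC)c(OC)c1 | intermediate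
35 | CNP0309601.0 (34 with all twenty methoxy groups as hydroxyls) | Oc1cc(O)c(Oc2cc(O)c(Oc3cc(O)c(O)c(O)c3Oc3cc(O)c(Oc4c(Oc5cc(O)c(O)c(Oc6cc(O)c(O)c(O)c6Oc6cc(O)c(O)c(O)c6)c5)cc(O)c(O)c4O)c(O)c3)c(O)c2)c(O)c1 | target

## Step count and least certain steps

Total: 19 steps. Longest linear sequence: 15 steps (steps 1, 2, 3, 5, 6, 7, 8, 10, 11, 12, 13, 16, 17, 18, 19).

Step 16 (key step). The most likely failure is loss of positional control: attack of the phenoxide of 24 at an ortho carbon in the first stage, and over-substitution or exchange of the aryloxy group already in place in the second. All three C–F carbons are activated by the same formyl group, so the discrimination rests on rate differences only. The fallback makes the two ring F ethers by two different mechanisms on a linchpin whose para position carries bromine. It sets out from 29, which displaces one of the two equivalent ortho fluorides of commercial 4-bromo-2,6-difluorobenzaldehyde (Cs2CO3, DMSO, 40 °C; bromide is a much poorer leaving group than fluoride in addition–elimination) to give 4-bromo-2-fluoro-6-(G–H aryloxy)benzaldehyde F1. Palladium-catalysed C–O coupling of F1 with 24 (Pd(OAc)2, 2-di-tert-butylphosphino-2',4',6'-triisopropylbiphenyl, K3PO4, toluene, 100 °C; zerovalent palladium inserts into the C–Br bond, and the non-polar medium suppresses uncatalysed fluoride displacement) then gives 31, where the route is rejoined.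

Step 10. The most likely failure is oxidation of the very electron-rich phenoxide of 17 by the quinone through electron transfer, or addition at a methoxy-bearing or the unsubstituted quinone carbon, because 19 is both an oxidant and an ambident acceptor. The fallback forms the ring E ether by fluoride displacement on an aldehyde and so also bypasses steps 11 to 13. 3,4,5-Trimethoxybenzaldehyde is fluorinated with 1-chloromethyl-4-fluoro-1,4-diazoniabicyclo[2.2.2]octane bis(tetrafluoroborate) (MeCN, 60 °C) to 2-fluoro-3,4,5-trimethoxybenzaldehyde F2. Compound 17 displaces its fluoride (Cs2CO3, DMSO, 120 °C) to give 3,4,5-trimethoxy-2-(A–B–C–D aryloxy)benzaldehyde F3. Peracid oxidation gives 3,4,5-trimethoxy-2-(A–B–C–D aryloxy)phenyl formate F4, and acidic methanolysis gives 24. The fallback sets out from 17 and returns at 24. It is not the first choice because the fluoride of F2 lies between a formyl and a methoxy group and para to a methoxy donor, so the tetra-ortho-substituted ether would have to form at a deactivated carbon.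

Step 11. The most likely failure is insufficient discrimination between the two hydroxyls of 21 (acylation at both, or at the crowded one), together with re-oxidation of 21 by air before acylation. The fallback sets out from 20 and replaces kinetic acylation by alkylation of the mono-phenoxide, where the more acidic and less shielded oxygen should react. After the same dithionite reduction, benzyl bromide with one equivalent of K2CO3 in acetone gives 4-(benzyloxy)-2,6-dimethoxy-3-(A–B–C–D aryloxy)phenol F5. Methylation (MeI, K2CO3, DMF) gives 1-(benzyloxy)-3,4,5-trimethoxy-2-(A–B–C–D aryloxy)benzene F6. Hydrogenolysis (H2, Pd/C, EtOAc) returns to the route at 24.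

Step 5. The most likely failure is slow turnover at copper, because the phenoxide of 8 is flanked by two methoxy groups; this leaves time for protodebromination of 10 and oxidative degradation of the phenoxide. The fallback uses uncatalysed addition–elimination on the fluoro analogue. Rieche formylation of commercial 5-fluoro-1,2,3-trimethoxybenzene gives 6-fluoro-2,3,4-trimethoxybenzaldehyde F7, whose fluoride is displaced by 8 (Cs2CO3, DMSO, 110 °C). The fallback sets out from 8 and returns at 11.

Step 19. The most likely failure is incomplete cleavage of the twenty methyl ethers as partly cleaved boron aryloxides precipitate, and oxidative darkening of the polyphenol during isolation. The fallback sets out from 34 and isolates the product through a stable derivative. The crude material from the BBr3 treatment is peracetylated (Ac2O, pyridine, rt) to the henicosaacetate of 35 F8, which is purified on silica while under-cleaved fractions are returned to BBr3. Hydrazinolysis of F8 (N2H4·H2O, THF/MeOH, 0 °C, Ar), where hydrazine also acts as an antioxidant, then releases 35.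

## Further compounds

F1 | step 16 | 4-bromo-2-fluoro-6-[3,4,5-trimethoxy-2-(3,4,5-trimethoxyphenoxy)phenoxy]benzaldehyde | O=Cc1c(F)cc(Br)cc1Oc1cc(OC)c(OC)c(OC)c1Oc1cc(OC)c(OC)c(OC)c1
F2 | step 10 | 2-fluoro-3,4,5-trimethoxybenzaldehyde | O=Cc1cc(OC)c(OC)c(OC)c1F
F3 | step 10 | 3,4,5-trimethoxy-2-(A–B–C–D aryloxy)benzaldehyde | O=Cc1cc(OC)c(OC)c(OC)c1Oc1c(OC)cc(Oc2c(Oc3c(OC)cc(Oc4c(OC)cc(OC)cc4OC)cc3OC)cc(OC)c(OC)c2OC)cc1OC
F4 | step 10 | 3,4,5-trimethoxy-2-(A–B–C–D aryloxy)phenyl formate | O=COc1cc(OC)c(OC)c(OC)c1Oc1c(OC)cc(Oc2c(Oc3c(OC)cc(Oc4c(OC)cc(OC)cc4OC)cc3OC)cc(OC)c(OC)c2OC)cc1OC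
F5 | step 11 | 4-(benzyloxy)-2,6-dimethoxy-3-(A–B–C–D aryloxy)phenol | Oc1c(OC)cc(OCc2ccccc2)c(Oc2c(OC)cc(Oc3c(Oc4c(OC)cc(Oc5c(OC)cc(OC)cc5OC)cc4OC)cc(OC)c(OC)c3OC)cc2OC)c1OC
F6 | step 11 | 1-(benzyloxy)-3,4,5-trimethoxy-2-(A–B–C–D aryloxy)benzene | COc1cc(OCc2ccccc2)c(Oc2c(OC)cc(Oc3c(Oc4c(OC)cc(Oc5c(OC)cc(OC)cc5OC)cc4OC)cc(OC)c(OC)c3OC)cc2OC)c(OC)c1OC
F7 | step 5 | 6-fluoro-2,3,4-trimethoxybenzaldehyde | O=Cc1c(F)cc(OC)c(OC)c1OC
F8 | step 19 | henicosaacetate of 35 (all twenty-one hydroxyls as acetates) | CC(=O)Oc1cc(OC(C)=O)c(Oc2cc(OC(C)=O)c(Oc3cc(OC(C)=O)c(OC(C)=O)c(OC(C)=O)c3Oc3cc(OC(C)=O)c(Oc4c(Oc5cc(OC(C)=O)c(OC(C)=O)c(Oc6cc(OC(C)=O)c(OC(C)=O)c(OC(C)=O)c6Oc6cc(OC(C)=O)c(OC(C)=O)c(OC(C)=O)c6)c5)cc(OC(C)=O)c(OC(C)=O)c4OC(C)=O)c(OC(C)=O)c3)c(OC(C)=O)c2)c(OC(C)=O)c1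
A1 | alternative 1 | 4-[4-(benzyloxy)-3,5-dimethoxyphenoxy]-5-[2,6-dimethoxy-4-(2,4,6-trimethoxyphenoxy)phenoxy]-2,3-dimethoxyphenol | Oc1cc(Oc2c(OC)cc(Oc3c(OC)cc(OC)cc3OC)cc2OC)c(Oc2cc(OC)c(OCc3ccccc3)c(OC)c2)c(OC)c1OC
A2 | alternative 1 | 2-[4-(ethynyloxy)-3,5-dimethoxyphenoxy]-1,3,5-trimethoxybenzene | C#COc1c(OC)cc(Oc2c(OC)cc(OC)cc2OC)cc1OC
A3 | alternative 1 | 2-[4-(benzyloxy)-3,5-dimethoxyphenoxy]-3,4-dimethoxycyclobut-2-en-1-one (racemic) | O=C1C(Oc2cc(OC)c(OCc3ccccc3)c(OC)c2)=C(OC)C1OC
A4 | alternative 2 | methyl 2-hydroxy-3-methoxy-5-(A–B–C aryloxy)benzoate | COC(=O)c1cc(Oc2c(Oc3c(OC)cc(Oc4c(OC)cc(OC)cc4OC)cc3OC)cc(OC)c(OC)c2OC)cc(OC)c1O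
A5 | alternative 2 | 1,4-dimethoxy-1,3-bis(trimethylsilyloxy)buta-1,3-diene | COC=C(O[Si](C)(C)C)C=C(OC)O[Si](C)(C)C
A6 | alternative 2 | 2-(A–B–C aryloxy)propanedial | O=CC(C=O)Oc1c(Oc2c(OC)cc(Oc3c(OC)cc(OC)cc3OC)cc2OC)cc(OC)c(OC)c1OC
A7 | alternative 3 | 3,4,5-trimethoxy-2-(3,4,5-trimethoxyphenoxy)phenol | Oc1cc(OC)c(OC)c(OC)c1Oc1cc(OC)c(OC)c(OC)c1
A8 | alternative 3 | 3,4-dimethoxy-4-(1-methoxyethenyl)-2-(3,4,5-trimethoxyphenoxy)cyclobut-2-en-1-one (racemic) | O=C1C(Oc2cc(OC)c(OC)c(OC)c2)=C(OC)C1(OC)C(OC)=C
A9 | alternative 3 | 3-methoxy-4-(3,4,5-trimethoxyphenoxy)cyclobut-3-ene-1,2-dione | COC1=C(Oc2cc(OC)c(OC)c(OC)c2)C(=O)C1=O
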